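Every flask here is reckoned by setting its time scales against the asked time, and the number carried along is the clearing order.

the same everywhere: free catalyst 0.5 mol%; second catalyst 2.5 mol%

|  | substrate | coupling partner | remark | time |
|---|---|---|---|---|
| teal | 0.0044 M | 1.3 equiv | run made earlier |  |
| ochre | 0.057 M | 1.3 equiv | run made earlier |  |
| elm | 0.030 M | 1.30 equiv |  | 3.0 h |
| maple | 0.012 M | 1.30 equiv |  | 3.0 h |
| alder | 0.0050 M | 1.30 equiv |  | 3.0 h |
| ash | 0.080 M | 1.30 equiv |  | 3.0 h |
| birch | 0.010 M | 1.30 equiv |  | 3.0 h |
| oak | 0.020 M | 1.30 equiv |  | 3.0 h |

| run | time / min | product / % | substrate / % |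
|---|---|---|---|
| teal | 6.00 | 0 | 96.7 |
| teal | 20.0 | 0 | 85.2 |
| teal | 40.0 | 0 | 71.9 |
| teal | 50.0 | 0.7 | 66.0 |
| teal | 80.0 | 1.8 | 51.9 |
| teal | 90.0 | 3.0 | 48.5 |
| teal | 120 | 4.3 | 38.0 |
| ochre | 20.0 | 10.4 | 50.1 |
| ochre | 40.0 | 26.4 | 24.4 |
| ochre | 50.0 | 35.4 | 17.5 |
| ochre | 80.0 | 59.2 | 6.7 |
| ochre | 90.0 | 64.3 | 3.5 |
| ochre | 120 | 78.4 | 0.7 |

(scatter of a reading: 1 percentage point)

* ranking by amount of product, in percent of the substrate charged, from high to low, at 3.0 h (elm / maple / alder / ash / birch / oak)
* the amount of product, in percent of the substrate charged of the flask you put first, at 3.0 h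
* the amount of product, in percent of the substrate charged of the flask you put last, at 3.0 h



The ladder, fastest first, is read from the two runs and carries their scatter:

1. Ochre loses substrate with a pseudo-first-order constant of 0.0353 min⁻¹, a half-life of 19.7 min.

2. Ochre's balance shows an unread stock between substrate and product, and product grows from that stock with a constant near 0.0182 min⁻¹, a half-time of 38.0 min, so handover in ochre is slower than clearing.

3. Teal loses substrate with 0.00806 min⁻¹, a half-life of 86.0 min.

4. The asked time, 3.0 h, stands next.

5. Teal's handover comes last, near 0.00120 min⁻¹, a half-time of about 577 min. This is a rough reading, since it rests on a rise of 2.5 percentage points against a scatter of 1 point, but teal's handover still reads slower than teal's clearing.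

6. With the loading of free catalyst the same in teal and ochre, catalyst concentration goes with substrate concentration, so the two clearing constants over the two concentrations give 0.576, the clearing order: the power of catalyst concentration by which the constant of substrate loss rises.

7. My own reckoning scales teal's constant by this power to 0.00868 min⁻¹ for alder, which leaves 21.0% of alder's substrate at 3.0 h. For ash it gives a half-life of 16.2 min.

The forecast gives ash > elm > oak > maple > birch > alder, with 97% first and 11% last, on the ground that “catalyst concentration follows substrate concentration, so product rises with concentration”.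

The flasks give ash > elm > oak > maple > birch > alder, with 97.9% in ash and 12.4% in alder, so the forecast held.

    substrate + free catalyst → free catalyst + open intermediate (k = 55000 L mol⁻¹ h⁻¹)
    second catalyst + open intermediate ⇌ catalyst intermediate (K = 870 L mol⁻¹, k = 880 L mol⁻¹ h⁻¹)
    coupling partner + catalyst intermediate → second catalyst + product (k = 3200 L mol⁻¹ h⁻¹)
    2 free catalyst ⇌ resting dimer, settled at all times (K = 82000 L mol⁻¹)

Alder kept 20.3% of its substrate against the reckoned 21.0%. Alder's neighbour, charged with 2 mol% of free catalyst instead of 0.5 mol%, is reckoned by the clearing order at a constant of 0.0193 min⁻¹, which leaves 3.10% of its substrate. That neighbour shows 2.73% of substrate, 79.5% as open intermediate and 17.4% as product.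

(The earlier runs and the new flask are simulated for substances that don't exist; noise was put on by code.)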